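Time in the flask was my way in: at 2.50 d the south-east run, which had red's recipe, stood at 59.2% of L, and I took that reading for red.

common to all: Q 1.05 equiv
- south-east: X 11 mM; E 3.3 mM; run made earlier
- north: X 11 mM; E 4.9 mM; run made earlier
- blue: X 11 mM (fed, over 2.50 d); E 3.30 mM; a stirred flask in which X is dosed at a steady rate over 2.50 d without added volume, worked up at 2.5 d; time 2.5 d
- green: X 11 mM; E 3.30 mM; a single well-mixed tank run continuously and read at steady state, 12.5 d in it on average
- red: X 11 mM; E 3.30 mM; everything together in a closed stirred flask, run for 2.5 d; time 2.5 d
- teal: X 11 mM; E 3.30 mM; one stirred flow tank at steady state, fed with the mixture as stated, mean residence time 2.5 d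

south-east run (percent of the X charged)

| time / d | L / % |
|---|---|
| 0.208 | 8.9 |
| 0.333 | 12.9 |
| 0.500 | 18.9 |
| 0.625 | 24.0 |
| 1.04 | 35.9 |
| 1.67 | 48.9 |
| 2.50 | 59.2 |

north run (percent of the X charged)

| time / h | L / % |
|---|---|
| 1.33 | 1.2 |
| 2.00 | 2.2 |
| 3.00 | 3.6 |
| 5.00 | 8.1 |
| 8.00 | 13.2 |
| 12.0 | 18.1 |
| 20.0 | 28.7 |

(standard deviation of a reading: 0.5 percentage points)

- the set-up with the highest amount of L at the outlet or at the end, in percent of the X put in ("none" if the first two lie within 2 percentage points) (blue / green / red / teal / none)
- amount of L at the outlet or at the end, in percent of the X put in, blue
- amount of L at the outlet or at the end, in percent of the X put in, green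
- amount of L at the outlet or at the end, in percent of the X put in, red
- amount of L at the outlet or at the end, in percent of the X put in, teal

- the stated concentrations are those of everything mixed, before any reaction; amounts are the same in each set-up
- the analysis behind the earlier runs scatters by 0.5 percentage points, standard deviation
- steps that have been proposed: X + Q <-> Z; Z -> L; Q + E -> D
- the feed brings no volume worth counting
- the earlier runs were made in a closed, stirred flask

I asked first what the end state must be. With Q at 1.05 equiv, and E taking at most its own charge of Q to D, the end yield of L lies between 75.0%, if Q is used up, and 100%, if all of X becomes L. Then I asked how fast that end is approached. The last south-east reading gave 0.623 /d towards the lower end and 0.359 /d towards the upper. This is the approach constant, the apparent first-order rate constant of a climb to the end yield: ln(end yield over what is still missing), per unit time.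

For blue I made an estimate, not a bound: I let each portion of X climb the south-east curve for its own age, although the portions share one charge of Q, and so set blue at that curve averaged over the dosing time. That curve bends over, so the average lies between its chord, 29.6%, and its value at mid-dosing, 40.2%. The climb tightens this: end yield minus L over (approach constant times dosing time) gave 34.0% to 37.0%. Taking the climb as first order, I set a tank at steady state at end yield times kτ/(1+kτ), where k is the approach constant and τ the residence time. That gave green 66.5% to 81.8% and teal 45.7% to 47.3%. Green's lower end stood higher than anything else I had, so I named green.

The forecast also named green, with blue 43%, green 68%, red 59.3% and teal 46.5%, saying “slow dosing keeps X low and time is short”. Its green and teal fell inside my ranges, but its blue stood above even the looser top of my averaged estimate.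

The flask gave green as best, with blue 37.3%, green 68.6%, red 58.9% and teal 44.4%. Blue lay 0.30 percentage points above my tightened top, and teal 1.3 points below my range.

    X + Q ⇌ Z (K = 100 /M, k = 0.820 /M/min)
    Z → L (k = 8.40 × 10⁻⁴ /min)
    Q + E → D (k = 0.0290 /M/min)

The neighbour is red's flask read at 6.0 d. The approach constants give 73.2% towards the lower end and 88.4% towards the upper. That flask held 77.4% of L, with 20.5% of X left.

The numbers in the tables are simulated with made-up constants; noise was put on by code.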